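## Retrosynthetic overview

1. Target 16 ⇐ γ-selective (reverse) prenyl–aryl Suzuki coupling on bromo-isoflavan 15, so the terminal alkene never meets iodine(III), Lewis acid or silane.
2. 15 ⇐ reductive removal of the C2 acetate, then MOM cleavage, from isoflavan-2-yl acetate 13.
3. 13 ⇐ (E)-2-cinnamylphenol 10 by one iodine(III) cascade: 6-endo O–C2 closure to a flavan, then 2→3 aryl shift; this sets C3.
4. 10 ⇐ 2'-hydroxychalcone 8 by deoxygenative reduction; 8 ⇐ Claisen–Schmidt condensation of acetophenone 7 with aldehyde 5.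
5. 5 ⇐ syringol 1 (MOM, dibromination, mono Br/Li–DMF). Rings A and B are bought; ring C is the only ring formed (step 7).

Assumption: the facial sense of the lactate-derived iodane on this alkene is not known in advance; the (S,S)-reagent is written, and if it gives the 3R series its (R,R)-enantiomer is used with nothing else changed.
Assumption: the iodane is a known reagent (from 2-iodoresorcinol and methyl D-lactate, recovered as the iodoarene) and is treated as a reagent, not as a route step.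

## Route

Step 1
Reactants: 1 2,6-dimethoxyphenol
Product: 2 1,3-dimethoxy-2-(methoxymethoxy)benzene
Conditions: NaH, MOMCl, THF/DMF, 0 °C → rt
Reagents that add atoms: chloromethyl methyl ether, COCCl
Why: Williamson-type O-alkylation of the hindered phenoxide; the MOM group shields this phenol from organolithium, base and iodine(III) and makes the central oxygen a weak director.

Step 2
Reactants: 2 1,3-dimethoxy-2-(methoxymethoxy)benzene
Product: 3 1,5-dibromo-2,4-dimethoxy-3-(methoxymethoxy)benzene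
Conditions: NBS (2.2 equiv), MeCN, 0 °C → rt
Reagents that add atoms: N-bromosuccinimide, O=C1CCC(=O)N1Br
Why: Electrophilic aromatic bromination; each outer OMe directs ortho/para, so the two positions ortho to one OMe and para to the other react, as in 1,2,3-trimethoxybenzene.

Step 3
Reactants: 3 1,5-dibromo-2,4-dimethoxy-3-(methoxymethoxy)benzene
Product: 5 5-bromo-2,4-dimethoxy-3-(methoxymethoxy)benzaldehyde, via aryllithium 4 (not isolated)
Conditions: n-BuLi (1.0 equiv), THF, −78 °C; DMF; aq NH4Cl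
Reagents that add atoms: N,N-dimethylformamide, CN(C)C=O
Why: Br/Li exchange on the symmetric dibromide stops after one exchange because the aryllithium resists a second, and DMF formylation (Bouveault type) gives the aldehyde.

Step 4
Reactants: 6 1-(2,4-dihydroxyphenyl)ethanone
Product: 7 1-[2-hydroxy-4-(methoxymethoxy)phenyl]ethanone
Conditions: MOMCl (1.1 equiv), K2CO3, acetone, rt
Reagents that add atoms: chloromethyl methyl ether, COCCl
Why: Selective Williamson etherification; the 2-OH is hydrogen-bonded to the ketone, so only the 4-OH is alkylated.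

Step 5
Reactants: 7 1-[2-hydroxy-4-(methoxymethoxy)phenyl]ethanone; 5 5-bromo-2,4-dimethoxy-3-(methoxymethoxy)benzaldehyde
Product: 8 (2E)-3-[5-bromo-2,4-dimethoxy-3-(methoxymethoxy)phenyl]-1-[2-hydroxy-4-(methoxymethoxy)phenyl]prop-2-en-1-one
Conditions: KOH (50% aq), EtOH, rt; AcOH to pH 5
Reagents that add atoms: none
Why: Claisen–Schmidt aldol condensation of a non-enolisable aldehyde gives the E-enone under thermodynamic control; MOM ethers and the aryl bromide are inert to hydroxide.

Step 6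
Reactants: 8 (2E)-3-[5-bromo-2,4-dimethoxy-3-(methoxymethoxy)phenyl]-1-[2-hydroxy-4-(methoxymethoxy)phenyl]prop-2-en-1-one
Product: 10 2-{(2E)-3-[5-bromo-2,4-dimethoxy-3-(methoxymethoxy)phenyl]prop-2-en-1-yl}-5-(methoxymethoxy)phenol, via aryl ethyl carbonate 9 (not isolated)
Conditions: ClCO2Et, Et3N, THF, 0 °C; then NaBH4, THF/H2O, 0 °C → rt
Reagents that add atoms: none
Why: Deoxygenation of a 2'-hydroxychalcone through its carbonate: borohydride reduces the ketone, ethyl carbonate is expelled to an o-quinone methide, and a second hydride adds at the methide carbon, giving the (E)-2-cinnamylphenol with the alkene geometry kept.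

Step 7
Reactants: 10 2-{(2E)-3-[5-bromo-2,4-dimethoxy-3-(methoxymethoxy)phenyl]prop-2-en-1-yl}-5-(methoxymethoxy)phenol
Product: 13 (3S)-3-[5-bromo-2,4-dimethoxy-3-(methoxymethoxy)phenyl]-7-(methoxymethoxy)-3,4-dihydro-2H-chromen-2-yl acetate (C2 epimers), via aryl trimethylsilyl ether 11 (not isolated), via trans-flavan-3-yl-λ3-iodane 12 (not isolated)
Conditions: HMDS (0.6 equiv), cat. TMSCl, CH2Cl2, 40 °C, evaporate; (S,S)-lactate aryl-I(OAc)2 (1.3 equiv), TMSOTf (1.0 equiv), CH2Cl2, −78 → −40 °C; Et3N, aq NaHCO3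
Reagents that add atoms: dimethyl (2S,2'S)-2,2'-{[2-(diacetoxy-λ3-iodanyl)-1,3-phenylene]bis(oxy)}dipropanoate (supplies the C2 acetate), COC(=O)[C@H](C)Oc1cccc(O[C@@H](C)C(=O)OC)c1[I](OC(C)=O)OC(C)=O
Why: Proposed new method: the triflate-activated chiral iodane adds to one face of the E-styrene, the silyl-capped phenol oxygen (capped so that iodine(III) cannot oxidise the phenol) closes 6-endo and anti onto the benzylic carbon with loss of TMS to give flavan 12 (the chalcone-isomerase event), and the B-ring aryl, anti to C3–I in the trans-diaxial conformer, then shifts from C2 to C3 with inversion as the iodoarene leaves (the isoflavone-synthase event) while acetate caps the C2 oxocarbenium, so C3 (S) is fixed only by the alkene face the reagent chooses; the closest known chemistry is the enantioselective iodine(III)-mediated oxidative 1,2-aryl migration of aryl alkenes and chalcones with lactate-derived iodanes, the iodine(III) flavanone-to-isoflavone shift, and the aryl migration of 2,3-trans-flavan-3-yl sulfonates.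

Step 8
Reactants: 13 (3S)-3-[5-bromo-2,4-dimethoxy-3-(methoxymethoxy)phenyl]-7-(methoxymethoxy)-3,4-dihydro-2H-chromen-2-yl acetate
Product: 15 (3S)-3-(5-bromo-3-hydroxy-2,4-dimethoxyphenyl)-3,4-dihydro-2H-chromen-7-ol, via bis-MOM bromo-isoflavan 14 (not isolated)
Conditions: Et3SiH (5 equiv), BF3·OEt2, CH2Cl2, −78 °C; then MeOH, conc. HCl, 45 °C
Reagents that add atoms: none
Why: Reductive deacetoxylation of an α-acetoxy ether: the acetate ionises exocyclically to the cyclic oxocarbenium, which excess silane traps at −78 °C before C3–H can be lost, so C3 stays S; acid methanolysis then removes both MOM acetals.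

Step 9
Reactants: 15 (3S)-3-(5-bromo-3-hydroxy-2,4-dimethoxyphenyl)-3,4-dihydro-2H-chromen-7-ol
Product: 16 (3S)-3-[3-hydroxy-2,4-dimethoxy-5-(2-methylbut-3-en-2-yl)phenyl]-3,4-dihydro-2H-chromen-7-ol
Conditions: prenylBpin (1.5 equiv), t-BuXPhos Pd G3 (3 mol %), aq K3PO4, MeCN, 70 °C
Reagents that add atoms: 4,4,5,5-tetramethyl-2-(3-methylbut-2-en-1-yl)-1,3,2-dioxaborolane, CC(C)=CCB1OC(C)(C)C(C)(C)O1
Why: γ-Selective allyl–aryl Suzuki–Miyaura coupling: SE2' transmetalation places Pd on the tertiary carbon and a bulky di-tert-butylbiarylphosphine (ligand recalled from memory, to be confirmed by a short screen) forces reductive elimination before σ–π–σ isomerisation, giving the 1,1-dimethylallyl group; the phenols are tolerated as phenoxides and C3 is untouched.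

## Compound list

1 | 2,6-dimethoxyphenol (syringol) | COc1cccc(OC)c1O | starting material
2 | 1,3-dimethoxy-2-(methoxymethoxy)benzene | COCOc1c(OC)cccc1OC | intermediate
3 | 1,5-dibromo-2,4-dimethoxy-3-(methoxymethoxy)benzene | COCOc1c(OC)c(Br)cc(Br)c1OC | intermediate
4 | [5-bromo-2,4-dimethoxy-3-(methoxymethoxy)phenyl]lithium | [Li]c1cc(Br)c(OC)c(OCOC)c1OC | intermediate (not isolated)
5 | 5-bromo-2,4-dimethoxy-3-(methoxymethoxy)benzaldehyde | COCOc1c(OC)c(C=O)cc(Br)c1OC | intermediate
6 | 1-(2,4-dihydroxyphenyl)ethanone | CC(=O)c1ccc(O)cc1O | starting material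
7 | 1-[2-hydroxy-4-(methoxymethoxy)phenyl]ethanone | CC(=O)c1ccc(OCOC)cc1O | intermediate
8 | (2E)-3-[5-bromo-2,4-dimethoxy-3-(methoxymethoxy)phenyl]-1-[2-hydroxy-4-(methoxymethoxy)phenyl]prop-2-en-1-one | COCOc1ccc(C(=O)/C=C/c2cc(Br)c(OC)c(OCOC)c2OC)c(O)c1 | intermediate
9 | 2-{(2E)-3-[5-bromo-2,4-dimethoxy-3-(methoxymethoxy)phenyl]prop-2-enoyl}-5-(methoxymethoxy)phenyl ethyl carbonate | COCOc1ccc(C(=O)/C=C/c2cc(Br)c(OC)c(OCOC)c2OC)c(OC(=O)OCC)c1 | intermediate (not isolated)
10 | 2-{(2E)-3-[5-bromo-2,4-dimethoxy-3-(methoxymethoxy)phenyl]prop-2-en-1-yl}-5-(methoxymethoxy)phenol | COCOc1ccc(C/C=C/c2cc(Br)c(OC)c(OCOC)c2OC)c(O)c1 | intermediate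
11 | {2-[(2E)-3-[5-bromo-2,4-dimethoxy-3-(methoxymethoxy)phenyl]prop-2-en-1-yl]-5-(methoxymethoxy)phenoxy}trimethylsilane | COCOc1ccc(C/C=C/c2cc(Br)c(OC)c(OCOC)c2OC)c(O[Si](C)(C)C)c1 | intermediate (not isolated)
12 | acetoxy{(2R,3S)-2-[5-bromo-2,4-dimethoxy-3-(methoxymethoxy)phenyl]-7-(methoxymethoxy)-3,4-dihydro-2H-chromen-3-yl}{2,6-bis[(1S)-2-methoxy-1-methyl-2-oxoethoxy]phenyl}-λ3-iodane | COCOc1ccc2c(c1)O[C@H](c1cc(Br)c(OC)c(OCOC)c1OC)[C@@H]([I](OC(C)=O)c1c(O[C@@H](C)C(=O)OC)cccc1O[C@@H](C)C(=O)OC)C2 | intermediate (not isolated)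
13 | (3S)-3-[5-bromo-2,4-dimethoxy-3-(methoxymethoxy)phenyl]-7-(methoxymethoxy)-3,4-dihydro-2H-chromen-2-yl acetate (C2 epimers, C2 left undefined) | COCOc1ccc2c(c1)OC(OC(C)=O)[C@H](c1cc(Br)c(OC)c(OCOC)c1OC)C2 | intermediate
14 | (3S)-3-[5-bromo-2,4-dimethoxy-3-(methoxymethoxy)phenyl]-7-(methoxymethoxy)-3,4-dihydro-2H-chromene | COCOc1ccc2c(c1)OC[C@H](c1cc(Br)c(OC)c(OCOC)c1OC)C2 | intermediate (not isolated)
15 | (3S)-3-(5-bromo-3-hydroxy-2,4-dimethoxyphenyl)-3,4-dihydro-2H-chromen-7-ol | Oc1ccc2c(c1)OC[C@H](c1cc(Br)c(OC)c(O)c1OC)C2 | intermediate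
16 | (3S)-3-[3-hydroxy-2,4-dimethoxy-5-(2-methylbut-3-en-2-yl)phenyl]-3,4-dihydro-2H-chromen-7-ol | C=CC(C)(C)c1cc([C@H]2COc3cc(O)ccc3C2)c(OC)c(O)c1OC | target

## Step count and risks

Total step count: 9. Longest linear sequence: 8 (steps 1, 2, 3, 5, 6, 7, 8, 9).

Three steps most likely to fail:

**Step 7.** Iodine(III) may attack the electron-rich A ring, O1 may shift instead of the aryl group (ring contraction to a 2-benzyl-dihydrobenzofuran), or the ee may be modest. The fallback sets out from chalcone 8 and moves the aryl shift to the chalcone level. Tl(NO3)3·3H2O in MeOH/HC(OMe)3 gives the racemic 2-[5-bromo-2,4-dimethoxy-3-(methoxymethoxy)phenyl]-1-[2-hydroxy-4-(methoxymethoxy)phenyl]-3,3-dimethoxypropan-1-one F1. PPTS in warm toluene closes it to 3-[5-bromo-2,4-dimethoxy-3-(methoxymethoxy)phenyl]-7-(methoxymethoxy)-4H-chromen-4-one F2. Asymmetric transfer hydrogenation with RuCl[(S,S)-TsDPEN](p-cymene) and HCO2H/Et3N, a dynamic kinetic resolution through the isoflavanone, then sets C3 and C4 together and gives (3S,4S)-3-[5-bromo-2,4-dimethoxy-3-(methoxymethoxy)phenyl]-7-(methoxymethoxy)-3,4-dihydro-2H-chromen-4-ol F3. Et3SiH/BF3·OEt2 at −78 °C removes the benzylic hydroxyl and the route is rejoined at 14, in the acid stage of step 8.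

**Step 8.** The C2 oxocarbenium can lose the C3 proton (4H-chromene, loss of ee) before the silane traps it. The fallback sets out from 13 and avoids the cation. DIBAL-H in CH2Cl2 (−78 → 0 °C) cleaves the acetate and reduces the lactol to 2-{(2S)-2-[5-bromo-2,4-dimethoxy-3-(methoxymethoxy)phenyl]-3-hydroxypropyl}-5-(methoxymethoxy)phenol F4. Mitsunobu etherification (PPh3, DIAD, THF) of the primary alcohol by the phenol closes the pyran and comes back to the route at 14.

**Step 9.** γ-Selectivity and formation of the quaternary carbon next to OMe on a bis-phenoxide are uncertain. The fallback sets out from 14 (isolated by stopping step 8 before the acid stage) and builds the group in two C–C steps. Pd-catalysed α-arylation of isobutyraldehyde (Pd(OAc)2, rac-BINAP, Cs2CO3, dioxane, 80 °C) gives 2-{2,4-dimethoxy-3-(methoxymethoxy)-5-[(3S)-7-(methoxymethoxy)-3,4-dihydro-2H-chromen-3-yl]phenyl}-2-methylpropanal F5. Wittig methylenation (Ph3P=CH2, THF) gives (3S)-3-[2,4-dimethoxy-3-(methoxymethoxy)-5-(2-methylbut-3-en-2-yl)phenyl]-7-(methoxymethoxy)-3,4-dihydro-2H-chromene F6. HCl/MeOH at 40 °C removes the MOM groups and arrives at 16.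

## Further compounds

F1 | step 7 | 2-[5-bromo-2,4-dimethoxy-3-(methoxymethoxy)phenyl]-1-[2-hydroxy-4-(methoxymethoxy)phenyl]-3,3-dimethoxypropan-1-one (racemic) | COCOc1ccc(C(=O)C(C(OC)OC)c2cc(Br)c(OC)c(OCOC)c2OC)c(O)c1
F2 | step 7 | 3-[5-bromo-2,4-dimethoxy-3-(methoxymethoxy)phenyl]-7-(methoxymethoxy)-4H-chromen-4-one | O=c1c(-c2cc(Br)c(OC)c(OCOC)c2OC)coc2cc(OCOC)ccc12
F3 | step 7 | (3S,4S)-3-[5-bromo-2,4-dimethoxy-3-(methoxymethoxy)phenyl]-7-(methoxymethoxy)-3,4-dihydro-2H-chromen-4-ol | COCOc1ccc2c(c1)OC[C@H](c1cc(Br)c(OC)c(OCOC)c1OC)[C@@H]2O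
F4 | step 8 | 2-{(2S)-2-[5-bromo-2,4-dimethoxy-3-(methoxymethoxy)phenyl]-3-hydroxypropyl}-5-(methoxymethoxy)phenol | COCOc1ccc(C[C@H](CO)c2cc(Br)c(OC)c(OCOC)c2OC)c(O)c1
F5 | step 9 | 2-{2,4-dimethoxy-3-(methoxymethoxy)-5-[(3S)-7-(methoxymethoxy)-3,4-dihydro-2H-chromen-3-yl]phenyl}-2-methylpropanal | COCOc1ccc2c(c1)OC[C@H](c1cc(C(C)(C)C=O)c(OC)c(OCOC)c1OC)C2
F6 | step 9 | (3S)-3-[2,4-dimethoxy-3-(methoxymethoxy)-5-(2-methylbut-3-en-2-yl)phenyl]-7-(methoxymethoxy)-3,4-dihydro-2H-chromene | COCOc1ccc2c(c1)OC[C@H](c1cc(C(C)(C)C=C)c(OC)c(OCOC)c1OC)C2
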